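The earlier runs and the new flask come from a simulation with made-up constants.

We follow the product, taken as one for each coupling partner used, so the product readings give [coupling partner].

| flask | solid substrate | coupling partner | initiator | remark | time |
|---|---|---|---|---|---|
| winter | 10 mM | 20 mM | 1 mM | run made earlier |  |
| spring | 40 mM | 20 mM | 1 mM | run made earlier |  |
| autumn | 20 mM | 20 mM | 0.50 mM | run made earlier |  |
| flask | 20 mM | 20.0 mM | 1.0 mM |  | 2.5 min |

- winter (time / s: product / %): 10.0: 17; 25.0: 44; 40.0: 74; 60.0: 98; 90.0: 97
- spring (time / s: product / %): 10.0: 3; 25.0: 8; 40.0: 20; 60.0: 27; 90.0: 32
- autumn (time / s: product / %): 20.0: 8; 40.0: 29; 50.0: 34; 80.0: 44; 90.0: 51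

(standard deviation of a reading: 2 percentage points)

- solid, in amounts per volume of the solution: solid substrate
- at the start none of the solid substrate is in solution

- beta: doubling the amount of coupling partner, all else as stated
- alpha: doubling the dissolution coefficient of the solid substrate, all else as stated
- delta: doubling the solubility of the solid substrate, all else as stated

- amount of product at 2.5 min, in percent of the solid substrate charged
- the change that raises the amount of product at 2.5 min, in percent of the solid substrate charged most ("none" if none brings more than 2 percentage points) (beta / alpha / delta / none)
- amount of product at 2.5 min, in percent of the solid substrate charged, after delta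

1. In the flask: solid substrate, none of it dissolved at the start, stirred with coupling partner and initiator.

2. The spring run at 90.0 s reads 0.0114 s⁻¹. This is the partner constant: the ln of starting [coupling partner] over present [coupling partner], divided by the time, a pseudo-first-order constant.

3. The winter run at 40.0 s, with a quarter of that solid substrate, reads 0.0116 s⁻¹, about the same.

4. When you come at 2.5 min, we expect 18.2% of the coupling partner left, so product at 81.8% of the solid substrate charged.

5. Leave the solid substrate alone. For delta we simply assume the same constant, which the runs neither prove nor test, so we expect delta to stay near 81.8%. Beta would use 32.7 mM of coupling partner, more than the 20 mM of solid substrate, so we choose beta.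

6. The forecast gives 83%, beta and 97% after delta, holding that “Delta doubles the rate”.

7. The flask gives 81.1%, and 81.1% after delta, a gain of 0.059 percentage points, while beta gains 17 points.

    initiator → 2 initiating radical (k = 0.00478 s⁻¹)
    starting material + initiating radical → capped initiator + first chain carrier (k = 6.37 × 10⁵ M⁻¹ s⁻¹)
    coupling partner + first chain carrier → product + second chain carrier (k = 9650 M⁻¹ s⁻¹)
    starting material + second chain carrier → released group + first chain carrier (k = 9690 M⁻¹ s⁻¹)
    first chain carrier → ended carrier (k = 3.06 s⁻¹)
    2 first chain carrier → ended chains (k = 1.20 × 10⁶ M⁻¹ s⁻¹)
    solid substrate ⇌ starting material, rate k7*(cs7 - [starting material]) while solid is left; crystals form when [starting material] > cs7 (solubility = 6.60 mM, k = 0.0320 s⁻¹)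

The flask keeps 19% of its coupling partner against our 18.2%. With 5.0 mM of coupling partner, the partner constant again leaves 18.2% of that charge, which makes product 20.5% of the solid substrate charged; that neighbouring flask holds 20.3%.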